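**Assumption:** the target SMILES contains no stereocentre or other stereogenic element, so the compound is achiral and "single enantiomer" is met by the constitution alone.

**Retrosynthetic overview**
- Both C-prenyl bonds (ring A C5 and ring B C2') are cut at once by a double retro-aromatic-Claisen, back to the 4-O,3'-O-bis(1,1-dimethylallyl) ether of 2,3',4-trihydroxybenzophenone. The chelated 2-OH is silylated in the flask to steer ring A to C5.
- The two tertiary allyl ethers come from the bis(1,1-dimethylpropargyl) ether by Lindlar semi-hydrogenation; that ether comes from chemoselective O-alkylation of the two non-chelated phenols.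
- The aryl–CO bond of the unsubstituted core comes from resorcinol and 3-hydroxybenzoic acid.
- Both benzene rings are bought intact: no ring is formed, no stereocentre is set and no protecting group is isolated.

**Step 1**
Reactants: 1 resorcinol; 2 3-hydroxybenzoic acid
Product: 3 (2,4-dihydroxyphenyl)(3-hydroxyphenyl)methanone
Conditions: BF3·OEt2 (neat), 90 °C; then aq. NaOAc, 60 °C
Reagents that add atoms: none
Why: Friedel–Crafts (Nencki-type) acylation of resorcinol by the BF3-activated acid occurs at C4, ortho and para to the two OH groups, and the deactivated ketone product resists a second acylation.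

**Step 2**
Reactants: 3 (2,4-dihydroxyphenyl)(3-hydroxyphenyl)methanone; 4 3-chloro-3-methylbut-1-yne (2.4 equiv)
Product: 5 [2-hydroxy-4-(2-methylbut-3-yn-2-yloxy)phenyl][3-(2-methylbut-3-yn-2-yloxy)phenyl]methanone
Conditions: K2CO3, KI (cat.), CuI (cat.), acetone, 55 °C, N2
Reagents that add atoms: 3-chloro-3-methylbut-1-yne (compound 4), CC(C)(Cl)C#C
Why: Copper-assisted propargylic etherification (Williamson type, via the copper acetylide-stabilised tertiary cation) alkylates the acidic 4-OH and the free 3'-OH, while the 2-OH, hydrogen-bonded to the ketone and hindered, stays untouched.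

**Step 3**
Reactants: 5 [2-hydroxy-4-(2-methylbut-3-yn-2-yloxy)phenyl][3-(2-methylbut-3-yn-2-yloxy)phenyl]methanone
Product: 6 [2-hydroxy-4-(2-methylbut-3-en-2-yloxy)phenyl][3-(2-methylbut-3-en-2-yloxy)phenyl]methanone
Conditions: H2 (1 atm, stopped at 2 equiv uptake), Lindlar catalyst, quinoline, EtOAc, rt
Reagents that add atoms: none
Why: Lindlar semi-hydrogenation on lead-poisoned palladium stops at the terminal alkenes and leaves the diaryl ketone and the aryl ethers alone.

**Step 4**
Reactants: 6 [2-hydroxy-4-(2-methylbut-3-en-2-yloxy)phenyl][3-(2-methylbut-3-en-2-yloxy)phenyl]methanone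
Product: 9 cudraphenone B, via 2-O-TMS bis-ether 7 (not isolated), via tris-TMS ether 8 (not isolated)
Conditions: N,O-bis(trimethylsilyl)acetamide (BSA, 6 equiv), PhNEt2, 60 °C then 150 °C; then K2CO3 (cat.), MeOH, rt
Reagents that add atoms: none
Why: Proposed new method: transient silylation of the chelated 2-OH by BSA removes the hydrogen-bond (bond-fixation) bias that sends a 4-O-allyl group of a free 2-hydroxyaryl ketone to C3, so the two aromatic Claisen [3,3] shifts of the 1,1-dimethylallyl ethers deliver linear prenyl groups to C5 (para to the 2-OSiMe3 donor and less hindered) and to C2' (the ortho carbon next to the electron-withdrawing aroyl group, the usual preference of aryl allyl ethers with a meta acceptor), while excess BSA caps the new phenols against chroman formation and methanolysis then frees all three OH groups; the closest known reactions are the thermal Claisen rearrangement of aryl 1,1-dimethylallyl ethers in N,N-diethylaniline and the C5-selective rearrangement of 2-O-alkylated 4-allyloxyaryl ketones.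

**Compound list**
1 | resorcinol (benzene-1,3-diol) | Oc1cccc(O)c1 | starting material
2 | 3-hydroxybenzoic acid | OC(=O)c1cccc(O)c1 | starting material
3 | (2,4-dihydroxyphenyl)(3-hydroxyphenyl)methanone | O=C(c1ccc(O)cc1O)c1cccc(O)c1 | intermediate
4 | 3-chloro-3-methylbut-1-yne | CC(C)(Cl)C#C | starting material
5 | [2-hydroxy-4-(2-methylbut-3-yn-2-yloxy)phenyl][3-(2-methylbut-3-yn-2-yloxy)phenyl]methanone | C#CC(C)(C)Oc1ccc(C(=O)c2cccc(OC(C)(C)C#C)c2)c(O)c1 | intermediate
6 | [2-hydroxy-4-(2-methylbut-3-en-2-yloxy)phenyl][3-(2-methylbut-3-en-2-yloxy)phenyl]methanone | C=CC(C)(C)Oc1ccc(C(=O)c2cccc(OC(C)(C)C=C)c2)c(O)c1 | intermediate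
7 | 2-O-trimethylsilyl ether of 6 (not isolated) | C=CC(C)(C)Oc1ccc(C(=O)c2cccc(OC(C)(C)C=C)c2)c(O[Si](C)(C)C)c1 | intermediate
8 | tris(trimethylsilyl) ether of cudraphenone B (not isolated) | CC(C)=CCc1cc(C(=O)c2cccc(O[Si](C)(C)C)c2CC=C(C)C)c(O[Si](C)(C)C)cc1O[Si](C)(C)C | intermediate
9 | cudraphenone B, [2,4-dihydroxy-5-(3-methylbut-2-en-1-yl)phenyl][3-hydroxy-2-(3-methylbut-2-en-1-yl)phenyl]methanone (achiral, no stereodescriptors) | CC(C)=CCc1cc(C(=O)c2cccc(O)c2CC=C(C)C)c(O)cc1O | target

**Total step count:** 4
**Longest linear sequence:** 4 steps (1 → 3 → 5 → 6 → 9)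

**Three steps most likely to fail**

Step 4 (double Claisen) is the riskiest. Migration on ring B can also go to C4', migration on ring A can go to C3 if the silyl masking is incomplete, and the tertiary ethers can fragment. The fallback sets out from 1 and comes back at 9, and replaces pericyclic prenyl delivery by cross-coupling at C–Br bonds whose positions are fixed by the building blocks. Resorcinol 1 is monobrominated (NBS, MeCN, 0 °C) to 4-bromoresorcinol F1. F1 is acylated at C6 with commercial 2-bromo-3-hydroxybenzoic acid (BF3·OEt2, 90 °C) to (5-bromo-2,4-dihydroxyphenyl)(2-bromo-3-hydroxyphenyl)methanone F2. Peracetylation (Ac2O, pyridine, DMAP) gives the dibromo triacetate F3. A double Stille coupling with tributyl(3-methylbut-2-en-1-yl)stannane (Pd(PPh3)4, DMF, 90 °C) gives the bis-prenyl triacetate F4, and K2CO3 in MeOH at 0 °C releases 9.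

Step 2 (double O-alkylation with a tertiary propargylic chloride) is second. Elimination of the chloride, incomplete bis-alkylation or partial alkylation of the 2-OH can occur. The fallback sets out from 3 and comes back at 6, so that 5 and step 3 are bypassed. It is a Pd(0)-catalysed decarboxylative O-allylation (Tsuji–Trost type). Compound 3 is treated with tert-butyl 2-methylbut-3-en-2-yl carbonate F5 (made from 2-methylbut-3-en-2-ol, n-BuLi and Boc2O; 2.2 equiv) and Pd(PPh3)4 (3 mol%) in THF at 0 °C. The phenoxides attack the more substituted allyl terminus under kinetic control and give the bis(1,1-dimethylallyl) ether 6 directly.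

Step 1 (Friedel–Crafts acylation with an unprotected hydroxy acid) is third. Self-esterification of 2 and a stubborn BF2 chelate of the product can depress the yield. The fallback sets out from 1 and comes back at 3, and uses a nitrile instead of an acylium electrophile (Houben–Hoesch reaction). Resorcinol 1 and commercial 3-hydroxybenzonitrile are treated with ZnCl2 and HCl gas in Et2O at 0 °C, which precipitates (2,4-dihydroxyphenyl)(3-hydroxyphenyl)methaniminium chloride F6. Heating F6 in water hydrolyses it to 3.

**Further compounds**
F1 | step 4 | 4-bromoresorcinol (4-bromobenzene-1,3-diol) | Oc1ccc(Br)c(O)c1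
F2 | step 4 | (5-bromo-2,4-dihydroxyphenyl)(2-bromo-3-hydroxyphenyl)methanone | O=C(c1cc(Br)c(O)cc1O)c1cccc(O)c1Br
F3 | step 4 | dibromo triacetate, (2,4-diacetoxy-5-bromophenyl)(3-acetoxy-2-bromophenyl)methanone | CC(=O)Oc1cc(OC(C)=O)c(C(=O)c2cccc(OC(C)=O)c2Br)cc1Br
F4 | step 4 | bis-prenyl triacetate, tri-O-acetylcudraphenone B | CC(=O)Oc1cc(OC(C)=O)c(C(=O)c2cccc(OC(C)=O)c2CC=C(C)C)cc1CC=C(C)C
F5 | step 2 | tert-butyl 2-methylbut-3-en-2-yl carbonate | C=CC(C)(C)OC(=O)OC(C)(C)C
F6 | step 1 | (2,4-dihydroxyphenyl)(3-hydroxyphenyl)methaniminium chloride | [Cl-].[NH2+]=C(c1ccc(O)cc1O)c1cccc(O)c1
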